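The product of the charges, GQ, is 0.240 M^2 in birch and 0.240 M^2 in alder, so the larger G of birch buys nothing through that product; here is the quick number you asked for.

| setting | alder | ash | birch |
|---|---|---|---|
| G | 0.400 M | 0.400 M | 1.20 M |
| Q | 0.600 M | 0.600 M | 0.200 M |
| L | 8.00 × 10⁻⁴ M | 8.00 × 10⁻⁴ M | 8.00 × 10⁻⁴ M |
| E |  | 0.120 M |  |
| time |  |  | 7.9 min |

| run | time / min | [E] / M |
|---|---|---|
| alder run | 1.3 | 0.0516 |
| alder run | 2.6 | 0.0996 |
| alder run | 4.0 | 0.1508 |
| alder run | 5.3 | 0.1860 |
| alder run | 6.6 | 0.2240 |
| alder run | 7.9 | 0.2617 |
| ash run | 1.3 | 0.1661 |
| ash run | 2.6 | 0.2143 |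
| ash run | 4.0 | 0.2556 |
| ash run | 5.3 | 0.2943 |
| ash run | 6.6 | 0.3271 |
| ash run | 7.9 | 0.3621 |

(each reading ± 0.002 M)

- E in the birch run at 7.9 min, as a share of the G charged
- which of these the readings show (the two partners rest in a complex / the product ties up the catalyst / the substrate is lost by itself / an uncatalysed path runs beside / nothing beyond the main steps)

- Overall: G + Q -> E, with L as catalyst.
- Constant volume, constant temperature.
- A reading of a species includes what of it is bound.

In alder the mean rate went from 0.0377 M/min up to the third reading to 0.0284 M/min after it, a gentler fall than GQ took, from 0.170 M^2 to 0.0763 M^2 at mid-stretch. I therefore assumed the form for two partners sharing one catalyst, rate = GQ/(D times W squared), with D the value of GQ over the rate in the first stretch of alder, 271 M·s, and W the crowding, the root of the ratio of GQ over the rate to D. W is one in the first stretch of alder by construction and 0.771 in the second. That is a fall of 1.75 /M for each M of E made, which I call the crowding slope.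

Ash, which is alder plus E, made 0.242 M by the last reading against 0.2617 M in alder, so I concluded that E ties up L.

G and Q fall together in both runs, so the readings could not split that slope. Charging it all to G was my commitment, not a reading. It put W in birch at 2.53 and the opening rate at 0.00827 M/min, below alder's first-stretch mean. With Q the limiting reagent, I ran birch as pseudo-first-order in Q at 0.0414 /min, which gave 4.65% of the G charged.

The forecast, which held that the “catalyst is therefore close to saturated”, said 13.4% and the product ties up the catalyst, well above my figure.

The flask gave 4.68% and the product ties up the catalyst.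

    L + G ⇌ LG, settled at all times (10.20 /M)
    L + Q ⇌ LQ, settled at all times (1.760 /M)
    LG + LQ → E + 2 L (5.478 × 10⁵ /M/min)
    L + E ⇌ LE, settled at all times (1.940 /M)

In birch, the step in which LG meets LQ made 0.0561 M of E while G went from 1.20 M to 1.14 M and Q from 0.200 M to 0.144 M, at a mean W of 2.51. In ash, the same step ran beside LE, and after the third reading, at 0.189 M made, W read 0.839, above the 0.801 that the crowding slope gives from alder at that amount.

The earlier runs and the new flask were generated by integration with made-up constants.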